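(The data were generated by integration with constants of no real substance; noise was put on by code.)

I chose to compare these flasks by how much substrate a dose of enzyme can consume before it dies.

all flasks: substrate 10 mM (fed, over 5.0 h)

| run | free enzyme | temperature | remark | time |
|---|---|---|---|---|
| Saturday's | 0.50 µM | 45 °C | run made earlier |  |
| Wednesday's | 0.75 µM | 56 °C | run made earlier |  |
| south-west | 1.0 µM | 40 °C |  | 50 h |
| south | 1.0 µM | 60 °C |  | 50 h |

| run | time / h | target / % | substrate / % |
|---|---|---|---|
| Saturday's | 6.00 | 6.0 | 90.1 |
| Saturday's | 12.0 | 10.4 | 77.0 |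
| Saturday's | 20.0 | 15.1 | 62.6 |
| Saturday's | 25.0 | 17.5 | 55.3 |
| Saturday's | 30.0 | 18.8 | 48.4 |
| Saturday's | 40.0 | 20.3 | 37.7 |
| Wednesday's | 2.50 | 3.1 | 45.3 |
| Wednesday's | 5.00 | 6.2 | 89.4 |
| Wednesday's | 10.0 | 8.2 | 83.9 |
| Wednesday's | 12.0 | 8.8 | 83.4 |
| Wednesday's | 15.0 | 9.1 | 82.0 |
| Wednesday's | 20.0 | 9.1 | 81.7 |

(readings scatter by 0.3 percentage points)
- the best flask by amount of target, in percent of the substrate charged; "all alike" if 1.5 percentage points covers them all (south-west / south / all alike)
- amount of target at the end, in percent of the substrate charged, south-west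
- amount of target at the end, in percent of the substrate charged, south
- the analysis behind the earlier runs scatters by 0.3 percentage points, standard deviation
- percentages count the whole charge, also what has not yet gone in

I took substrate loss as pseudo-first-order, with constant kc proportional to free enzyme concentration c, and with that enzyme dying at constant kd. Wednesday's substrate readings levelled off near their last value, 81.7 %, and their approach to that level read as kd = 0.251 h⁻¹. I defined the reach, the share of the charge consumed over the enzyme's life, as kc times the time integral of substrate present and enzyme surviving, with substrate rising steadily through the feed and then taken as the full charge. Wednesday's loss then gave kc = 0.0804 h⁻¹.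

Saturday's kc read 0.0255 h⁻¹; set against Wednesday's per unit of c, it gave a temperature trend, and carrying that on put my kc for south at 0.137 h⁻¹. I guessed kd for south 3 times Wednesday's, 0.752 h⁻¹, so my estimate of the enzyme's lifetime there, 1.33 h, was shorter than the feed. South's reach came to 4.75 %. Wednesday's target per substrate consumed at 2.50 h read 66.0 %, which made my estimate for south 3.13 % target. For south-west I took Saturday's highest target reading, 20.3 %, more than my estimate for south.

The forecast named south-west, with 19.8 % and 1.9 %, saying of south that “the enzyme dies during the feed”.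

    free enzyme → unfolded enzyme (k = 1.10 × 10⁻⁶ s⁻¹, Ea = 221 kJ mol⁻¹)
    substrate + free enzyme → target + free enzyme, rate k2*[substrate]*[free enzyme]/(1 + ([substrate]/Km2)) (5.10 mM, k = 33.0 L mol⁻¹ s⁻¹, Ea = 43.0 kJ mol⁻¹)
    free enzyme + target → free enzyme + over-reaction product (k = 22.0 L mol⁻¹ s⁻¹, Ea = 52.0 kJ mol⁻¹)
    target ⇌ isomer of the product (K = 1.30, k = 7.60 × 10⁻⁵ s⁻¹, Ea = 100 kJ mol⁻¹, ΔH = −36.0 kJ mol⁻¹)
    (constants at 40 °C)

South-west ended at 15.8 % and south at 4.35 %, so south-west led. At the end of the feed, 5.00 h, south held 3.94 % of its catalyst as free enzyme and 93.2 % of its charge as substrate. South lost 7.43 % of its charge, 1.57 times my reach. At fixed temperature and feed my reach is proportional to c, so the neighbour of south charged with 0.0040 mM free enzyme had a reckoned reach of 19.0 %. It lost 25.7 %, which is 1.35 times that reach.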